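## Structural features

The target is a 2,3-dihydro-1-benzofuran in which ring A (the benzo ring) is fused to the five-membered ring O1–C2–C3–C3a–C7a; C2 carries a 4-hydroxyphenyl group (ring C) and C3 a 2,4-dihydroxybenzoyl group (ring B). C5, para to O1, carries a CH2CH2C(=O) chain that ends in a second 2,4-dihydroxyphenyl ketone (ring D). C2 and C3 are the only stereocentres; they are adjacent, both S, and the C2 aryl and C3 aroyl groups are trans. C3–H is alpha to an aryl ketone and benzylic to ring A, so C3 epimerises easily, and because trans is the more stable arrangement only C2 has to be set absolutely. The weak bond is C2–O1, a benzylic aryl ether para to the ring C phenol, which base or acid can open to a para-quinone methide (or, through the C3 enolate, to an alpha-aryl chalcone) with loss of the C2 configuration. The five phenols are sensitive to oxidation and rule out hydrogenolysis and strongly acidic deprotection. The real difficulty is therefore to fix C2 in a ring whose C–O bond is labile and to attach two electron-rich resorcinol ketones without harsh Friedel–Crafts conditions. The key step exploits the fact that C3 is both attached to ring A and alpha to the ketone, hence the carbon of a donor/acceptor diazo compound, while C2 is the methylene carbon of a 4-oxygenated benzyl aryl ether reached from C3 through C3a, C7a and O1, so that one of its C–H bonds lies 1,5 to the carbenoid carbon.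

## Logic of the disconnections

19 to 18: the five O–H bonds are traced back to O–Si bonds. Silyl ethers carry no activated C–H bond next to oxygen and come off with buffered fluoride near neutrality. The forward step must never expose the ring C phenoxide to base, because that opens C2–O1.

18 to 14 and 16: the aryl–CH2 bond at C5 is cut. A Heck reaction of an aryl bromide with a secondary allylic alcohol delivers the saturated aryl ketone directly, so no redox step follows. This removes ring D and the whole chain and leaves a bromide that is inert in all earlier steps. The forward step needs beta-hydride elimination toward the carbinol carbon (through 17) and a base mild enough for the silyl ethers.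

14 to 12 (through 13): the C2–C3 bond is cut, which opens the oxygen ring and removes both stereocentres at once. The precursor is acyclic, achiral and made of three aryl units. The forward step must select one of two enantiotopic benzylic hydrogens and must beat other carbenoid pathways; C3 is then settled by equilibration.

12 to 11: the C=N2 unit is removed. The methylene of 11 is flanked by the ketone and ring A and is the only acidic position, so diazo transfer needs no activating group.

11 to 7 and 10: the bond between the ketone carbonyl and ring B is cut. Acyl substitution on 7 stops at the ketone through a magnesium chelate. The forward step requires that the hindered aryl nucleophile adds faster than it deprotonates the methylene of 7.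

7 to 6, and 6 to 2 and 5: the amide C–N bond and then the benzyl C–O bond are cut. Etherification from the alcohol 5 avoids a 4-silyloxybenzyl halide, which ionises easily. Compound 6 is kept as an ester because it is also the branching point of the fallback for the key step.

2 to 1: the C–Br bond para to the phenol is cut; the phenol directs the bromination to the carbon that becomes C5.

5 to 4 to 3: the benzylic C–H (hydride reduction) and the O–Si bond are removed, leading to a commercial hydroxy aldehyde.

16 to 10 and 15: the carbinol–aryl bond is cut, so that the organomagnesium reagent that supplies ring B also supplies ring D. The forward step needs 1,2-addition to the enal and a cold quench, so that silicon does not move from the ortho oxygen to the new alkoxide.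

10 to 9, and 9 to 8: the C–Mg bond is traced back to a C–Br bond and the two O–Si bonds to phenols. One batch of 10, made once from 9, therefore serves both ketone rings. The forward step demands that silicon does not migrate from oxygen to the metalated carbon; magnesium and bulky silyl groups address this.

## Other disconnections considered

Alternative 1: The cut is made at both aryl–carbonyl bonds (C3 carbonyl to C4 of ring B, chain carbonyl to C4 of ring D). This leads back to the diacid A2 and two molecules of resorcinol A3. In the forward step BF3·OEt2 would convert both carboxylic acids of A2 into acylating species that attack A3 para to one hydroxyl and ortho to the other, giving the pivalate A1 without closing a ring.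
- In its favour: the resorcinol rings need no protection. Regiochemistry follows from the directing effects of A3. Two skeletal bonds form in one operation, against one in the chosen key step. The stereocentres of A2 could be set on a carboxylate substrate, the class for which carbenoid insertion into benzylic ether C–H bonds is best established; on that point this plan is better founded than the chosen one, and it needs no aryl organometallic reagent.
- Against it: hot Lewis acid meets the weak features of the skeleton. C2–O1 can be ionised (the pivalate only damps ring C as a donor). The acylium ion from the C3 acid is secondary and flanked by ring A, so loss of CO to an oxygen-stabilised benzylic cation competes. The hindered C3 acid should react more slowly than the chain acid, so forcing conditions fall on the more fragile site. The pivalate must then be removed with base or a nucleophile from a compound whose freed phenoxide can open C2–O1.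
- Comparison: structurally the key step builds no ring and no stereocentre, so an asymmetric ring construction of A2 is still needed beforehand. Mechanistically it runs through cations next to labile bonds, whereas the chosen plan forms C2–C3 irreversibly under neutral conditions. In step count the two are about equal: what is saved on protecting groups is spent on the propanoic acid chain and the pivalate.

Alternative 2: The cut is made at O1–C7a and leads to the open-chain syn-aldol A5. In the forward step Pd(OAc)2 with 2-(di-tert-butylphosphino)-1,1'-binaphthyl and Cs2CO3 would add zerovalent palladium into the C–Br bond, bind the C2 alkoxide, and close the ring by C–O reductive elimination from a six-membered palladacycle. This gives A4 with both stereocentres untouched.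
- In its favour: both stereocentres come from an oxazolidinone-directed boron aldol of an arylacetyl imide, whose sense and level of induction are predictable. On predictability of absolute configuration it is better than the chosen plan. The syn-aldol maps directly onto the trans ring, so no equilibration is needed. No diazo compound is handled. A Weinreb amide is already in place at C3.
- Against it: A5 is a beta-hydroxy carbonyl compound with an acidic alpha-aryl C–H bond. With carbonate at the temperature of C–O coupling, retro-aldol cleavage and dehydration are both open and both destroy the stereocentres. A secondary benzylic alkoxide on divalent palladium can undergo beta-hydride elimination in competition with slow C–O reductive elimination. The C5 chloride is a poorer handle than a bromide for the later chain attachment. The C3 ketone must still be made from A4 with the same hindered aryl nucleophile. MOM ethers need acid for removal, which threatens C2–O1 at the end.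
- Comparison: structurally the ring closure is equal to the chosen one (one ring, one bond) but sets no stereocentre. Mechanistically it is base-mediated palladium chemistry against a neutral carbenoid insertion. In step count it is longer by about two or three steps and uses chirality stoichiometrically, where the chosen plan uses a catalyst.

Alternative 3: The cut is made at O1–C2 and leads to the alpha-aryl chalcone A7. In the forward step the chiral phosphoric acid TRIP, of the appropriate hand, would shift A7 to its para-quinone methide enol A8 and guide the ring A phenol onto the methide carbon in a 5-exo-trig addition. Rearomatisation of ring C and ketonisation at C3 (trans by equilibration) would give A6.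
- In its favour: it mirrors the likely biogenesis, uses no metal and no diazo compound, and is the shortest of the four plans. On step economy it is better than the chosen plan. On structural gain it is the equal: one ring and two stereocentres in the key step.
- Against it: the bond formed is the labile one. With the ring C phenol free, A6 can return to A8 under the same acid, so the enantiomeric purity is only kinetic and can drain toward the racemate. The shift from A7 to A8 costs the aromaticity of ring C, so little A8 is present at any time. Four MOM ethers must then be removed with Brønsted acid from a compound that racemises through the same channel. A7 needs two phenols free and four protected, which constrains its synthesis.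
- Comparison: mechanistically this is a reversible C–O bond formation under catalyst control. The chosen plan forms a C–C bond irreversibly (loss of N2) while ring C is silylated, so C2–O1 stays locked until the last step. The chosen plan pays for that configurational security with more steps.

Key step: step 10

Remarks on the chemistry (assumptions and design decisions)
- Assumption: one enantiomer of Rh2(PTTL)4, dirhodium tetrakis[N-phthaloyl-tert-leucinate], is taken to deliver the (2S) configuration with an aroyl acceptor. That enantiomer is used in step 10.
- The carbenoid inserts into a C–H bond of the O–CH2 group. The O–CH2 bond itself stays intact and becomes O1–C2.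
- All five phenols are carried as triisopropylsilyl (TIPS) ethers, not tert-butyldimethylsilyl ethers. Aryl silyl ethers ortho or para to a ketone are cleaved by DBU and by warm base, both of which the route needs. A small silyl group ortho to an aryl–metal bond migrates from oxygen to carbon. The oxygen ortho to the ketone sits where it could attack the carbenoid through a five-membered oxonium ylide; the bulky TIPS group shields it.
- The 4-silyloxybenzyl group is introduced from the alcohol by Mitsunobu etherification, not from the labile benzyl halide.
- The arylmagnesium reagent 10 is prepared once as a titrated THF solution under argon and drawn on for steps 8 and 11 on the same day.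

## Route

Step 1
Reactants: 1 methyl 2-hydroxyphenylacetate
Product: 2 methyl 2-(5-bromo-2-hydroxyphenyl)acetate
Conditions: NBS, MeCN, 0 °C → rt
Reagents that add atoms: N-bromosuccinimide, O=C1CCC(=O)N1Br
Why: Electrophilic aromatic bromination directed by the phenol; the para position is free and less hindered than the remaining ortho position, so the bromide should enter at the carbon that becomes C5. The acid is carried as its methyl ester so that it neither lactonises onto the phenol nor interferes in step 4.

Step 2
Reactants: 3 4-hydroxybenzaldehyde
Product: 4 4-(triisopropylsilyloxy)benzaldehyde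
Conditions: TIPSCl, imidazole, DMF, rt
Reagents that add atoms: chlorotriisopropylsilane, CC(C)[Si](Cl)(C(C)C)C(C)C
Why: Imidazole-promoted silylation of a phenol; silylating the aldehyde first avoids any competition between a phenol and a benzylic alcohol.

Step 3
Reactants: 4 4-(triisopropylsilyloxy)benzaldehyde
Product: 5 [4-(triisopropylsilyloxy)phenyl]methanol
Conditions: NaBH4, MeOH, 0 °C
Reagents that add atoms: none
Why: Hydride reduction of an aryl aldehyde; the hindered aryl silyl ether should survive brief exposure to cold methanolic borohydride.

Step 4
Reactants: 2 methyl 2-(5-bromo-2-hydroxyphenyl)acetate; 5 [4-(triisopropylsilyloxy)phenyl]methanol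
Product: 6 methyl 2-[5-bromo-2-[[4-(triisopropylsilyloxy)phenyl]methoxy]phenyl]acetate
Conditions: PPh3, DIAD, THF, 0 °C → rt
Reagents that add atoms: none
Why: Mitsunobu etherification: the phenol is acidic enough to protonate the betaine and attacks the primary benzylic alkoxyphosphonium ion. Neutral conditions avoid a 4-silyloxybenzyl halide, which ionises readily toward a quinone-methide-like cation.

Step 5
Reactants: 6 methyl 2-[5-bromo-2-[[4-(triisopropylsilyloxy)phenyl]methoxy]phenyl]acetate
Product: 7 2-[5-bromo-2-[[4-(triisopropylsilyloxy)phenyl]methoxy]phenyl]-N-methoxy-N-methylacetamide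
Conditions: MeNH(OMe)·HCl, i-PrMgCl, THF, −20 → 0 °C
Reagents that add atoms: N,O-dimethylhydroxylamine hydrochloride, CNOC.Cl
Why: Aminolysis of the ester by the magnesium amide formed in the flask (Weinreb amide synthesis); at this temperature the electron-rich aryl bromide should not undergo halogen–magnesium exchange.

Step 6
Reactants: 8 4-bromoresorcinol
Product: 9 1-bromo-2,4-bis(triisopropylsilyloxy)benzene
Conditions: TIPSCl, imidazole, DMF, 40 °C
Reagents that add atoms: chlorotriisopropylsilane, CC(C)[Si](Cl)(C(C)C)C(C)C
Why: Double silylation of both phenols; the product is the common source of rings B and D.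

Step 7
Reactants: 9 1-bromo-2,4-bis(triisopropylsilyloxy)benzene
Product: 10 [2,4-bis(triisopropylsilyloxy)phenyl]magnesium bromide (titrated THF solution, LiCl-complexed)
Conditions: Mg turnings (cat. i-Bu2AlH activation), LiCl, THF, rt
Reagents that add atoms: magnesium, [Mg]
Why: Grignard reagent formation by insertion of magnesium into the aryl C–Br bond, accelerated by LiCl, which also keeps the arylmagnesium species in solution. Magnesium in place of lithium and TIPS in place of a smaller silyl group suppress anionic oxygen-to-carbon silyl migration (retro-Brook) from the ortho silyl ether, so the solution should hold its titre long enough to serve steps 8 and 11.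

Step 8
Reactants: 7 2-[5-bromo-2-[[4-(triisopropylsilyloxy)phenyl]methoxy]phenyl]-N-methoxy-N-methylacetamide; 10 [2,4-bis(triisopropylsilyloxy)phenyl]magnesium bromide
Product: 11 2-[5-bromo-2-[[4-(triisopropylsilyloxy)phenyl]methoxy]phenyl]-1-[2,4-bis(triisopropylsilyloxy)phenyl]ethanone
Conditions: THF, −20 → 0 °C; then aq NH4Cl
Reagents that add atoms: none
Why: Weinreb ketone synthesis: acyl substitution stops at the ketone because the chelated tetrahedral adduct collapses only on work-up. The ring A bromide is inert to an aryl Grignard reagent at 0 °C.

Step 9
Reactants: 11 2-[5-bromo-2-[[4-(triisopropylsilyloxy)phenyl]methoxy]phenyl]-1-[2,4-bis(triisopropylsilyloxy)phenyl]ethanone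
Product: 12 2-[5-bromo-2-[[4-(triisopropylsilyloxy)phenyl]methoxy]phenyl]-2-diazo-1-[2,4-bis(triisopropylsilyloxy)phenyl]ethanone
Conditions: p-ABSA, DBU, MeCN–THF, 0 °C → rt
Reagents that add atoms: 4-acetamidobenzenesulfonyl azide, CC(=O)Nc1ccc(cc1)S(=O)(=O)N=[N+]=[N-]
Why: Regitz diazo transfer: DBU deprotonates the methylene activated by the ketone and ring A, the enolate attacks the sulfonyl azide, and the triazene fragments to the diazo ketone and the sulfonamide. There is only one enolisable position, and TIPS ethers should tolerate DBU in dry medium.

Step 10
Reactants: 12 2-[5-bromo-2-[[4-(triisopropylsilyloxy)phenyl]methoxy]phenyl]-2-diazo-1-[2,4-bis(triisopropylsilyloxy)phenyl]ethanone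
Product: 14 (2S,3S)-5-bromo-3-[2,4-bis(triisopropylsilyloxy)benzoyl]-2-[4-(triisopropylsilyloxy)phenyl]-2,3-dihydro-1-benzofuran, via cis diastereomer 13 (not isolated)
Conditions: Rh2(PTTL)4 (2 mol%) of the hand that gives the (2S) configuration, PhMe, −40 °C; then DBU (0.3 equiv), rt
Reagents that add atoms: none
Why: The divalent rhodium carboxylate dimer binds the diazo carbon at an axial site, N2 leaves, and an electrophilic donor/acceptor carbenoid forms at the future C3 (donor ring A, acceptor the aroyl group). The carbenoid carbon engages one C–H bond of the O–CH2 group through a three-centre, hydride-transfer-like transition state in which C2–C3 forms as the hydrogen passes to C3. The closest known reaction type is the dirhodium carboxylate-catalysed intramolecular C–H insertion of aryldiazoacetates into benzylic ether C–H bonds, which gives 2-aryl-2,3-dihydrobenzofuran-3-carboxylates; here the acceptor is an aryl ketone. The closure is a 1,5-insertion that forms the five-membered ring O1–C2–C3–C3a–C7a; ylide formation at O1 would need a four-membered ring and should not compete. C2 is set by the catalyst: the phthalimido groups of the chiral carboxylates decide which enantiotopic benzylic hydrogen is replaced. C3 is first set kinetically (cis 13 expected) and then thermodynamically: DBU enolises the ketone and reprotonation places the aroyl group trans to the C2 aryl group. C2 should not be lost in this equilibration, because expulsion of O1 from the enolate is the reverse of a 5-endo-trig closure and the quinone methide path is blocked by the ring C silyl ether. The step needs insertion to outrun attack of the ortho silyloxy oxygen on the carbenoid, Wolff rearrangement and addition to an arene; the C–H bond is doubly activated by O1 and the electron-rich ring C, the TIPS group shields the ortho oxygen and offers no activated C–H bond, the low temperature disfavours rearrangement, and the bromide is inert.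

Step 11
Reactants: 10 [2,4-bis(triisopropylsilyloxy)phenyl]magnesium bromide; 15 acrolein (prop-2-enal)
Product: 16 1-[2,4-bis(triisopropylsilyloxy)phenyl]prop-2-en-1-ol (racemic)
Conditions: THF, −78 → −40 °C; then aq NH4Cl at −40 °C
Reagents that add atoms: none
Why: 1,2-Addition of an aryl Grignard reagent to the aldehyde of acrolein, favoured for a hard nucleophile at low temperature without copper. The carbinol centre is racemic and irrelevant, since it becomes a carbonyl in step 12; a cold quench forestalls silyl migration from the ortho oxygen to the new alkoxide.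

Step 12
Reactants: 14 (2S,3S)-5-bromo-3-[2,4-bis(triisopropylsilyloxy)benzoyl]-2-[4-(triisopropylsilyloxy)phenyl]-2,3-dihydro-1-benzofuran; 16 1-[2,4-bis(triisopropylsilyloxy)phenyl]prop-2-en-1-ol
Product: 18 (2S,3S)-3-[2,4-bis(triisopropylsilyloxy)benzoyl]-5-[3-[2,4-bis(triisopropylsilyloxy)phenyl]-3-oxopropyl]-2-[4-(triisopropylsilyloxy)phenyl]-2,3-dihydro-1-benzofuran, via enol 17 (not isolated)
Conditions: Pd(OAc)2 (5 mol%), P(t-Bu)3·HBF4 (10 mol%), Cy2NMe, dioxane, 70 °C
Reagents that add atoms: none
Why: Heck reaction with an allylic alcohol: zerovalent palladium adds into the C5–Br bond, the terminal alkene inserts with aryl transfer to its CH2 end, and beta-hydride elimination toward the carbinol carbon gives enol 17, which tautomerises to the saturated ketone. The bulky electron-rich phosphine allows oxidative addition to the electron-rich bromide at moderate temperature, and the amine base spares the silyl ethers. C3 stays trans because that is its equilibrium position, and C2 is not involved.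

Step 13
Reactants: 18 (2S,3S)-3-[2,4-bis(triisopropylsilyloxy)benzoyl]-5-[3-[2,4-bis(triisopropylsilyloxy)phenyl]-3-oxopropyl]-2-[4-(triisopropylsilyloxy)phenyl]-2,3-dihydro-1-benzofuran
Product: 19 1-(2,4-dihydroxyphenyl)-3-[(2S,3S)-3-(2,4-dihydroxybenzoyl)-2-(4-hydroxyphenyl)-2,3-dihydro-1-benzofuran-5-yl]propan-1-one (CNP0136359.1)
Conditions: TBAF, AcOH (1:1), THF, 0 °C → rt
Reagents that add atoms: none
Why: Fluoride cleaves the five aryl silyl ethers, driven by the Si–F bond and the phenoxide leaving groups. Acetic acid buffers the medium so that the freed ring C phenol is not held as a phenoxide that could open C2–O1 through a para-quinone methide, and the C3 ketone is not enolised; no stereocentre is touched.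

## Compound list

1 | methyl 2-hydroxyphenylacetate | COC(=O)Cc1ccccc1O | starting material
2 | methyl 2-(5-bromo-2-hydroxyphenyl)acetate | COC(=O)Cc1cc(Br)ccc1O | intermediate
3 | 4-hydroxybenzaldehyde | O=Cc1ccc(O)cc1 | starting material
4 | 4-(triisopropylsilyloxy)benzaldehyde | O=Cc1ccc(O[Si](C(C)C)(C(C)C)C(C)C)cc1 | intermediate
5 | [4-(triisopropylsilyloxy)phenyl]methanol | OCc1ccc(O[Si](C(C)C)(C(C)C)C(C)C)cc1 | intermediate
6 | methyl 2-[5-bromo-2-[[4-(triisopropylsilyloxy)phenyl]methoxy]phenyl]acetate | COC(=O)Cc1cc(Br)ccc1OCc1ccc(O[Si](C(C)C)(C(C)C)C(C)C)cc1 | intermediate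
7 | 2-[5-bromo-2-[[4-(triisopropylsilyloxy)phenyl]methoxy]phenyl]-N-methoxy-N-methylacetamide | CON(C)C(=O)Cc1cc(Br)ccc1OCc1ccc(O[Si](C(C)C)(C(C)C)C(C)C)cc1 | intermediate
8 | 4-bromoresorcinol (4-bromobenzene-1,3-diol) | Oc1ccc(Br)c(O)c1 | starting material
9 | 1-bromo-2,4-bis(triisopropylsilyloxy)benzene | Brc1ccc(O[Si](C(C)C)(C(C)C)C(C)C)cc1O[Si](C(C)C)(C(C)C)C(C)C | intermediate
10 | [2,4-bis(triisopropylsilyloxy)phenyl]magnesium bromide (titrated THF solution) | Br[Mg]c1ccc(O[Si](C(C)C)(C(C)C)C(C)C)cc1O[Si](C(C)C)(C(C)C)C(C)C | intermediate
11 | 2-[5-bromo-2-[[4-(triisopropylsilyloxy)phenyl]methoxy]phenyl]-1-[2,4-bis(triisopropylsilyloxy)phenyl]ethanone | O=C(Cc1cc(Br)ccc1OCc1ccc(O[Si](C(C)C)(C(C)C)C(C)C)cc1)c1ccc(O[Si](C(C)C)(C(C)C)C(C)C)cc1O[Si](C(C)C)(C(C)C)C(C)C | intermediate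
12 | 2-[5-bromo-2-[[4-(triisopropylsilyloxy)phenyl]methoxy]phenyl]-2-diazo-1-[2,4-bis(triisopropylsilyloxy)phenyl]ethanone | Brc1ccc(OCc2ccc(O[Si](C(C)C)(C(C)C)C(C)C)cc2)c(c1)C(=[N+]=[N-])C(=O)c1ccc(O[Si](C(C)C)(C(C)C)C(C)C)cc1O[Si](C(C)C)(C(C)C)C(C)C | intermediate
13 | (2S,3R)-5-bromo-3-[2,4-bis(triisopropylsilyloxy)benzoyl]-2-[4-(triisopropylsilyloxy)phenyl]-2,3-dihydro-1-benzofuran (cis) | Brc1ccc2c(c1)[C@@H](C(=O)c1ccc(O[Si](C(C)C)(C(C)C)C(C)C)cc1O[Si](C(C)C)(C(C)C)C(C)C)[C@@H](c1ccc(O[Si](C(C)C)(C(C)C)C(C)C)cc1)O2 | intermediate (not isolated)
14 | (2S,3S)-5-bromo-3-[2,4-bis(triisopropylsilyloxy)benzoyl]-2-[4-(triisopropylsilyloxy)phenyl]-2,3-dihydro-1-benzofuran (trans) | Brc1ccc2c(c1)[C@H](C(=O)c1ccc(O[Si](C(C)C)(C(C)C)C(C)C)cc1O[Si](C(C)C)(C(C)C)C(C)C)[C@@H](c1ccc(O[Si](C(C)C)(C(C)C)C(C)C)cc1)O2 | intermediate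
15 | acrolein (prop-2-enal) | C=CC=O | starting material
16 | 1-[2,4-bis(triisopropylsilyloxy)phenyl]prop-2-en-1-ol (racemic) | C=CC(O)c1ccc(O[Si](C(C)C)(C(C)C)C(C)C)cc1O[Si](C(C)C)(C(C)C)C(C)C | intermediate
17 | 1-[2,4-bis(triisopropylsilyloxy)phenyl]-3-[(2S,3S)-3-[2,4-bis(triisopropylsilyloxy)benzoyl]-2-[4-(triisopropylsilyloxy)phenyl]-2,3-dihydro-1-benzofuran-5-yl]prop-1-en-1-ol (enol, geometry not defined) | OC(=CCc1ccc2c(c1)[C@H](C(=O)c1ccc(O[Si](C(C)C)(C(C)C)C(C)C)cc1O[Si](C(C)C)(C(C)C)C(C)C)[C@@H](c1ccc(O[Si](C(C)C)(C(C)C)C(C)C)cc1)O2)c1ccc(O[Si](C(C)C)(C(C)C)C(C)C)cc1O[Si](C(C)C)(C(C)C)C(C)C | intermediate (not isolated)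
18 | (2S,3S)-3-[2,4-bis(triisopropylsilyloxy)benzoyl]-5-[3-[2,4-bis(triisopropylsilyloxy)phenyl]-3-oxopropyl]-2-[4-(triisopropylsilyloxy)phenyl]-2,3-dihydro-1-benzofuran | O=C(CCc1ccc2c(c1)[C@H](C(=O)c1ccc(O[Si](C(C)C)(C(C)C)C(C)C)cc1O[Si](C(C)C)(C(C)C)C(C)C)[C@@H](c1ccc(O[Si](C(C)C)(C(C)C)C(C)C)cc1)O2)c1ccc(O[Si](C(C)C)(C(C)C)C(C)C)cc1O[Si](C(C)C)(C(C)C)C(C)C | intermediate
19 | 1-(2,4-dihydroxyphenyl)-3-[(2S,3S)-3-(2,4-dihydroxybenzoyl)-2-(4-hydroxyphenyl)-2,3-dihydro-1-benzofuran-5-yl]propan-1-one | O=C(CCc1ccc2c(c1)[C@H](C(=O)c1ccc(O)cc1O)[C@@H](c1ccc(O)cc1)O2)c1ccc(O)cc1O | target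

## Step count and least certain steps

Total step count: 13. Longest linear sequence: 9 steps (2, 3, 4, 5, 8, 9, 10, 12, 13, counted from compound 3). Counted from compound 1 the sequence is 8 steps, and counted from compound 8 through compound 10 it is 7 steps.

Step 10 (key step). The most likely failure is poor discrimination between the two enantiotopic benzylic hydrogens, because the aroyl carbenoid is more reactive and differently shaped than the ester carbenoids for which phthalimido carboxylate catalysts are best established. A second risk is diversion of the carbenoid by attack of the ortho silyloxy oxygen (five-membered oxonium ylide followed by silyl shift) or by Wolff-type migration of ring B. The fallback moves the insertion to the ester stage, where neither ring B nor a ketone is present; it sets out from compound 6 and comes back to the route at compound 14. Diazo transfer to 6 (p-ABSA, DBU) would give methyl 2-[5-bromo-2-[[4-(triisopropylsilyloxy)phenyl]methoxy]phenyl]-2-diazoacetate F1. Insertion with Rh2(R-PTTL)4 in toluene at low temperature would give the cis ester methyl (2S,3R)-5-bromo-2-[4-(triisopropylsilyloxy)phenyl]-2,3-dihydro-1-benzofuran-3-carboxylate F2. Equilibration at C3 with DBU in toluene would give the trans ester methyl (2S,3S)-5-bromo-2-[4-(triisopropylsilyloxy)phenyl]-2,3-dihydro-1-benzofuran-3-carboxylate F3. Treatment with MeNH(OMe)·HCl and i-PrMgCl would give (2S,3S)-5-bromo-N-methoxy-N-methyl-2-[4-(triisopropylsilyloxy)phenyl]-2,3-dihydro-1-benzofuran-3-carboxamide F4, and addition of the Grignard reagent 10 would deliver 14.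

Step 8. The most likely failure is proton transfer from the acidic methylene of 7 to the hindered aryl Grignard reagent, which returns 7 in place of the ketone; a low titre of 10 from sluggish magnesium insertion in step 7 would show up here as well. The fallback replaces acyl substitution by aldehyde addition and oxidation and does not depend on 10; it sets out from compounds 7 and 9 and comes back at compound 11. Reduction of 7 with i-Bu2AlH at −78 °C would give 2-[5-bromo-2-[[4-(triisopropylsilyloxy)phenyl]methoxy]phenyl]acetaldehyde F5. Bromine–lithium exchange on 9 with t-BuLi at −78 °C would give [2,4-bis(triisopropylsilyloxy)phenyl]lithium F6, used at once at that temperature, where silyl migration is slow and addition to an aldehyde outruns enolisation. The adduct 2-[5-bromo-2-[[4-(triisopropylsilyloxy)phenyl]methoxy]phenyl]-1-[2,4-bis(triisopropylsilyloxy)phenyl]ethanol F7 would be oxidised with Dess–Martin periodinane to 11.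

Step 12. The most likely failure is beta-hydride elimination toward the ring A benzylic CH2, which leaves an aryl-substituted allylic alcohol in place of the ketone. Palladium hydride isomerisation of 16 to a propiophenone before coupling, and slow oxidative addition to the electron-rich bromide, are further risks. The fallback separates C–C bond formation from the redox adjustment; it sets out from compounds 16 and 14 and comes back at compound 18. Oxidation of 16 with MnO2 would give 1-[2,4-bis(triisopropylsilyloxy)phenyl]prop-2-en-1-one F8. A Heck reaction of 14 with this enone (Pd(OAc)2, P(o-tol)3, Et3N, MeCN, 80 °C), which can only eliminate to the conjugated product, would give (E)-1-[2,4-bis(triisopropylsilyloxy)phenyl]-3-[(2S,3S)-3-[2,4-bis(triisopropylsilyloxy)benzoyl]-2-[4-(triisopropylsilyloxy)phenyl]-2,3-dihydro-1-benzofuran-5-yl]prop-2-en-1-one F9. Conjugate reduction with [(Ph3P)CuH]6 in toluene, which leaves aryl ketones alone, would give 18.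

Step 13. The most likely failure is erosion of configuration at C2 by reversible opening of C2–O1 to a para-quinone methide once the ring C phenol is free in a medium that is locally basic; incomplete cleavage of the hindered ortho silyl ethers is the other risk. The fallback deprotects in two stages so that base and the free ring C phenol never coexist; it sets out from compound 18 and comes back at compound 19. K2CO3 in MeOH–THF at 0 °C should remove only the four carbonyl-activated aryl silyl ethers and give 1-(2,4-dihydroxyphenyl)-3-[(2S,3S)-3-(2,4-dihydroxybenzoyl)-2-[4-(triisopropylsilyloxy)phenyl]-2,3-dihydro-1-benzofuran-5-yl]propan-1-one F10. The remaining unactivated silyl ether would then be cleaved under acidic, non-basic conditions with HF·pyridine in THF–pyridine to give 19.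

## Further compounds

F1 | step 10 | methyl 2-[5-bromo-2-[[4-(triisopropylsilyloxy)phenyl]methoxy]phenyl]-2-diazoacetate | COC(=O)C(=[N+]=[N-])c1cc(Br)ccc1OCc1ccc(O[Si](C(C)C)(C(C)C)C(C)C)cc1
F2 | step 10 | methyl (2S,3R)-5-bromo-2-[4-(triisopropylsilyloxy)phenyl]-2,3-dihydro-1-benzofuran-3-carboxylate (cis) | Brc1ccc2c(c1)[C@@H](C(=O)OC)[C@@H](c1ccc(O[Si](C(C)C)(C(C)C)C(C)C)cc1)O2
F3 | step 10 | methyl (2S,3S)-5-bromo-2-[4-(triisopropylsilyloxy)phenyl]-2,3-dihydro-1-benzofuran-3-carboxylate (trans) | Brc1ccc2c(c1)[C@H](C(=O)OC)[C@@H](c1ccc(O[Si](C(C)C)(C(C)C)C(C)C)cc1)O2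
F4 | step 10 | (2S,3S)-5-bromo-N-methoxy-N-methyl-2-[4-(triisopropylsilyloxy)phenyl]-2,3-dihydro-1-benzofuran-3-carboxamide | Brc1ccc2c(c1)[C@H](C(=O)N(C)OC)[C@@H](c1ccc(O[Si](C(C)C)(C(C)C)C(C)C)cc1)O2
F5 | step 8 | 2-[5-bromo-2-[[4-(triisopropylsilyloxy)phenyl]methoxy]phenyl]acetaldehyde | O=CCc1cc(Br)ccc1OCc1ccc(O[Si](C(C)C)(C(C)C)C(C)C)cc1
F6 | step 8 | [2,4-bis(triisopropylsilyloxy)phenyl]lithium | [Li]c1ccc(O[Si](C(C)C)(C(C)C)C(C)C)cc1O[Si](C(C)C)(C(C)C)C(C)C
F7 | step 8 | 2-[5-bromo-2-[[4-(triisopropylsilyloxy)phenyl]methoxy]phenyl]-1-[2,4-bis(triisopropylsilyloxy)phenyl]ethanol (racemic) | OC(Cc1cc(Br)ccc1OCc1ccc(O[Si](C(C)C)(C(C)C)C(C)C)cc1)c1ccc(O[Si](C(C)C)(C(C)C)C(C)C)cc1O[Si](C(C)C)(C(C)C)C(C)C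
F8 | step 12 | 1-[2,4-bis(triisopropylsilyloxy)phenyl]prop-2-en-1-one | C=CC(=O)c1ccc(O[Si](C(C)C)(C(C)C)C(C)C)cc1O[Si](C(C)C)(C(C)C)C(C)C
F9 | step 12 | (E)-1-[2,4-bis(triisopropylsilyloxy)phenyl]-3-[(2S,3S)-3-[2,4-bis(triisopropylsilyloxy)benzoyl]-2-[4-(triisopropylsilyloxy)phenyl]-2,3-dihydro-1-benzofuran-5-yl]prop-2-en-1-one | O=C(/C=C/c1ccc2c(c1)[C@H](C(=O)c1ccc(O[Si](C(C)C)(C(C)C)C(C)C)cc1O[Si](C(C)C)(C(C)C)C(C)C)[C@@H](c1ccc(O[Si](C(C)C)(C(C)C)C(C)C)cc1)O2)c1ccc(O[Si](C(C)C)(C(C)C)C(C)C)cc1O[Si](C(C)C)(C(C)C)C(C)C
F10 | step 13 | 1-(2,4-dihydroxyphenyl)-3-[(2S,3S)-3-(2,4-dihydroxybenzoyl)-2-[4-(triisopropylsilyloxy)phenyl]-2,3-dihydro-1-benzofuran-5-yl]propan-1-one | O=C(CCc1ccc2c(c1)[C@H](C(=O)c1ccc(O)cc1O)[C@@H](c1ccc(O[Si](C(C)C)(C(C)C)C(C)C)cc1)O2)c1ccc(O)cc1O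
A1 | alternative 1 | 4-[(2S,3S)-3-(2,4-dihydroxybenzoyl)-5-[3-(2,4-dihydroxyphenyl)-3-oxopropyl]-2,3-dihydro-1-benzofuran-2-yl]phenyl 2,2-dimethylpropanoate | O=C(CCc1ccc2c(c1)[C@H](C(=O)c1ccc(O)cc1O)[C@@H](c1ccc(OC(=O)C(C)(C)C)cc1)O2)c1ccc(O)cc1O
A2 | alternative 1 | (2S,3S)-5-(2-carboxyethyl)-2-[4-(2,2-dimethylpropanoyloxy)phenyl]-2,3-dihydro-1-benzofuran-3-carboxylic acid | OC(=O)CCc1ccc2c(c1)[C@H](C(O)=O)[C@@H](c1ccc(OC(=O)C(C)(C)C)cc1)O2
A3 | alternative 1 | resorcinol (benzene-1,3-diol) | Oc1cccc(O)c1
A4 | alternative 2 | (2S,3S)-5-chloro-N-methoxy-N-methyl-2-[4-(methoxymethoxy)phenyl]-2,3-dihydro-1-benzofuran-3-carboxamide | Clc1ccc2c(c1)[C@H](C(=O)N(C)OC)[C@@H](c1ccc(OCOC)cc1)O2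
A5 | alternative 2 | (2S,3S)-2-(2-bromo-5-chlorophenyl)-3-hydroxy-N-methoxy-N-methyl-3-[4-(methoxymethoxy)phenyl]propanamide (syn) | Clc1ccc(Br)c(c1)[C@H](C(=O)N(C)OC)[C@@H](c1ccc(OCOC)cc1)O
A6 | alternative 3 | 1-[2,4-bis(methoxymethoxy)phenyl]-3-[(2S,3S)-3-[2,4-bis(methoxymethoxy)benzoyl]-2-(4-hydroxyphenyl)-2,3-dihydro-1-benzofuran-5-yl]propan-1-one | O=C(CCc1ccc2c(c1)[C@H](C(=O)c1ccc(OCOC)cc1OCOC)[C@@H](c1ccc(O)cc1)O2)c1ccc(OCOC)cc1OCOC
A7 | alternative 3 | (E)-1-[2,4-bis(methoxymethoxy)phenyl]-2-[5-[3-[2,4-bis(methoxymethoxy)phenyl]-3-oxopropyl]-2-hydroxyphenyl]-3-(4-hydroxyphenyl)prop-2-en-1-one | O=C(CCc1ccc(O)c(c1)/C(C(=O)c1ccc(OCOC)cc1OCOC)=C\c1ccc(O)cc1)c1ccc(OCOC)cc1OCOC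
A8 | alternative 3 | 1-[2,4-bis(methoxymethoxy)phenyl]-3-[3-[1-[2,4-bis(methoxymethoxy)phenyl]-1-hydroxy-3-(4-oxocyclohexa-2,5-dien-1-ylidene)prop-1-en-2-yl]-4-hydroxyphenyl]propan-1-one (para-quinone methide enol, enol geometry not defined) | OC(c1ccc(OCOC)cc1OCOC)=C(c1cc(CCC(=O)c2ccc(OCOC)cc2OCOC)ccc1O)C=C1C=CC(=O)C=C1
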